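**Retrosynthetic overview**
1. 23 ⇒ 22 (Si–O cleavage) ⇒ 21: ring-closing metathesis at C4=C5 closes the ten-membered carbocycle last.
2. 21 ⇒ 19 (acylation of C8–OH) ⇒ 16: a one-pot intramolecular epoxide alkylation (C7–C11) and Horner–Wadsworth–Emmons methylenation (C11=C13) closes the γ-lactone first.
3. Enabling feature: in the lactone ring O–C6–C7–C11–C12 the ring oxygen sits on C6, and C7–C11 is anti to the C8–O bond on the next ring carbon; O–C12(=O)–C11 is therefore the two-atom tether of an erythro trans-2,3-epoxy alcohol ester (C6 carbinol, C7–C8 epoxide).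
4. 16 ⇒ 14 (Sharpless epoxidation fixes C6, C7, C8) ⇒ 13 ⇒ enal 9 plus two Grignard reagents ⇒ 7 (cross-metathesis).
5. 7 ⇒ 5 ⇒ (S)-lactic acid: C10 is set by enolate alkylation in a temporary dioxolanone ring.

Key step: step 10

Remark: locants C1–C13 in the text are germacrane locants of 23 (C1 ketone, C4=C5, C6 lactone carbinol, C7, C8 ester carbinol, C10 tertiary carbinol, C11/C12 lactone α-carbon and carbonyl, C13 methylene); systematic names use their own locants.
Remark: 12 is handled as a starting material; it is a standard titrated THF solution made from commercial 4-bromo-2-methylbut-1-ene and magnesium.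

**Step 1**
Reactants: 1 (S)-lactic acid; 2 2,2-dimethylpropanal
Product: 3 (2S,5S)-2-tert-butyl-5-methyl-1,3-dioxolan-4-one
Conditions: TsOH·H2O (cat.), H2SO4 (cat.), pentane, reflux, Dean–Stark; crystallisation (pentane/Et2O, −78 °C)
Reagents that add atoms: none
Why: Acid-catalysed acetalisation with removal of water should give mainly the cis acetal under thermodynamic control, which is purified by crystallisation; C5 keeps the lactic acid configuration and directs the new acetal centre.

**Step 2**
Reactants: 3 (2S,5S)-2-tert-butyl-5-methyl-1,3-dioxolan-4-one; 4 3-bromoprop-1-ene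
Product: 5 (2S,5R)-2-tert-butyl-5-methyl-5-(prop-2-en-1-yl)-1,3-dioxolan-4-one
Conditions: LiN(iPr)2, THF, −78 °C; then 4, −78 to −30 °C
Reagents that add atoms: none
Why: Diastereoselective enolate alkylation (self-regeneration of stereocentres): the allyl group should enter anti to the tert-butyl group, replacing H with retention and setting the quaternary centre that becomes C10.

**Step 3**
Reactants: 5 (2S,5R)-2-tert-butyl-5-methyl-5-(prop-2-en-1-yl)-1,3-dioxolan-4-one
Product: 6 (2R)-2-hydroxy-N-methoxy-N,2-dimethylpent-4-enamide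
Conditions: MeNH(OMe)·HCl, iPrMgCl, THF, −20 to 0 °C
Reagents that add atoms: N,O-dimethylhydroxylamine hydrochloride CNOC.Cl
Why: Weinreb amide formation by aminolysis of the acylal-type lactone with the chloromagnesium amide should open the ring with loss of the aldehyde auxiliary and without touching the quaternary centre.

**Step 4**
Reactants: 6 (2R)-2-hydroxy-N-methoxy-N,2-dimethylpent-4-enamide
Product: 7 (2R)-N-methoxy-N,2-dimethyl-2-[(triethylsilyl)oxy]pent-4-enamide
Conditions: Et3SiOTf, 2,6-lutidine, CH2Cl2, 0 °C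
Reagents that add atoms: triethylsilyl trifluoromethanesulfonate CC[Si](CC)(CC)OS(=O)(=O)C(F)(F)F
Why: Silyl ether formation with the silyl triflate should mask the hindered tertiary hydroxyl for the organometallic, base and metathesis steps; no stereocentre is affected.

**Step 5**
Reactants: 7 (2R)-N-methoxy-N,2-dimethyl-2-[(triethylsilyl)oxy]pent-4-enamide; 8 (2E)-but-2-enal
Product: 9 (2R,4E)-N-methoxy-N,2-dimethyl-6-oxo-2-[(triethylsilyl)oxy]hex-4-enamide
Conditions: 8 (5 equiv), second-generation Hoveyda–Grubbs catalyst (5 mol%), CH2Cl2, 40 °C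
Reagents that add atoms: none
Why: Olefin cross-metathesis of the monosubstituted alkene with an enal partner should give the E-enal, and it is placed before the second chain alkene is introduced so that no ring closure can compete.

**Step 6**
Reactants: 9 (2R,4E)-N-methoxy-N,2-dimethyl-6-oxo-2-[(triethylsilyl)oxy]hex-4-enamide; 10 vinylmagnesium bromide
Product: 11 (2R,4E)-6-hydroxy-N-methoxy-N,2-dimethyl-2-[(triethylsilyl)oxy]octa-4,7-dienamide (both C6 epimers)
Conditions: 10 (1.1 equiv), THF, −78 °C; aq. NH4Cl
Reagents that add atoms: none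
Why: 1,2-Addition of the Grignard reagent to the enal at −78 °C, where the hindered Weinreb amide is inert, should give the bis-allylic alcohol; the new carbinol centre (C6) forms without control and is sorted out in step 8.

**Step 7**
Reactants: 11 (2R,4E)-6-hydroxy-N-methoxy-N,2-dimethyl-2-[(triethylsilyl)oxy]octa-4,7-dienamide; 12 3-methylbut-3-en-1-ylmagnesium bromide
Product: 13 (4E,7R)-3-hydroxy-7,11-dimethyl-7-[(triethylsilyl)oxy]dodeca-1,4,11-trien-8-one (both C3 epimers)
Conditions: 12 (3 equiv), THF, 0 °C to rt; aq. NH4Cl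
Reagents that add atoms: none
Why: Weinreb ketone synthesis: one equivalent of 12 is consumed by the hydroxyl group and a further one adds to the amide to give a chelated adduct that releases the ketone only on work-up, so over-addition is avoided and no stereocentre changes.

**Step 8**
Reactants: 13 (4E,7R)-3-hydroxy-7,11-dimethyl-7-[(triethylsilyl)oxy]dodeca-1,4,11-trien-8-one
Product: 14 (1R)-1-[(2R,3R)-3-{(2R)-2,6-dimethyl-3-oxo-2-[(triethylsilyl)oxy]hept-6-en-1-yl}oxiran-2-yl]prop-2-en-1-ol
Conditions: Ti(OiPr)4 (0.2 equiv), D-(−)-diisopropyl tartrate (0.25 equiv), t-BuOOH (0.6 equiv), 4 Å molecular sieves, CH2Cl2, −20 °C; chromatography, unreacted (3S)-13 recovered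
Reagents that add atoms: tert-butyl hydroperoxide CC(C)(C)OO
Why: Sharpless asymmetric epoxidation run as a kinetic resolution of the C6 epimers: with the D-(−)-tartrate the (3R)-epimer is the fast-reacting one and its E-alkene should be epoxidised to the erythro epoxy alcohol, so C7 and C8 are set by reagent control while the (3S)-epimer, the vinyl group and the isolated 1,1-disubstituted alkene are left.

**Step 9**
Reactants: 14 (1R)-1-[(2R,3R)-3-{(2R)-2,6-dimethyl-3-oxo-2-[(triethylsilyl)oxy]hept-6-en-1-yl}oxiran-2-yl]prop-2-en-1-ol; 15 (diethoxyphosphoryl)acetic acid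
Product: 16 (1R)-1-[(2S,3R)-3-{(2R)-2,6-dimethyl-3-oxo-2-[(triethylsilyl)oxy]hept-6-en-1-yl}oxiran-2-yl]prop-2-en-1-yl (diethoxyphosphoryl)acetate
Conditions: 15, DCC, DMAP (cat.), CH2Cl2, 0 °C to rt
Reagents that add atoms: none
Why: Steglich esterification of the secondary epoxy alcohol under neutral conditions should install the phosphonoacetate tether on O6 without Payne rearrangement or epoxide opening; the configuration is unchanged (the oxirane descriptor changes only through CIP priorities).

**Step 10**
Reactants: 16 (1R)-1-[(2S,3R)-3-{(2R)-2,6-dimethyl-3-oxo-2-[(triethylsilyl)oxy]hept-6-en-1-yl}oxiran-2-yl]prop-2-en-1-yl (diethoxyphosphoryl)acetate; 17 formaldehyde (as paraformaldehyde)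
Product: 19 (4R,5R)-5-ethenyl-4-{(1R,3R)-1-hydroxy-3,7-dimethyl-4-oxo-3-[(triethylsilyl)oxy]oct-7-en-1-yl}-3-methylideneoxolan-2-one, via phosphono lactone 18 (not isolated)
Conditions: KOtBu (1.05 equiv), THF (0.02 M), 0 to 45 °C; then (CH2O)n, 0 °C to rt
Reagents that add atoms: none
Why: Proposed new method: KOtBu deprotonates the phosphonoacetate CH2 of 16 and the stabilised carbanion attacks C7 of the trans-epoxide in an intramolecular SN2 reaction anti to the C7–O bond; the C8 alkoxide is then quenched by the more acidic C–H of phosphono lactone 18, and the regenerated phosphonate carbanion olefinates formaldehyde (Horner–Wadsworth–Emmons) to the exocyclic methylene, the closest known reaction types being the telescoped intramolecular Michael addition/olefination of phosphonoacetate esters of γ-hydroxy enones, the Stork epoxynitrile cyclisation and the C2-selective intramolecular opening of 2,3-epoxy alcohol carbamates. The γ-lactone, the only ring closed, forms by 5-exo-tet attack at the proximal epoxide carbon; because the exocyclic P=O group carries the charge, the ring ester need not stay planar, which is how this formally 5-(enolendo) closure is expected to proceed as it does in the Michael precedent. C7 is set by inversion at the epoxide carbon, C8 keeps the configuration of the epoxide oxygen and C6 is untouched, so the trans ring fusion and the anti C7–C11/C8–O relationship follow from the erythro trans-epoxy alcohol of step 8. The step needs attack at C7 and not at C8, and the lactone must stay on O6: the two-atom O–C(=O) tether makes attack at C8 a strained 6-endo opening, and the proton transfer that turns the C8 alkoxide into the non-electrophilic phosphonate enolate is relied on to suppress acyl transfer to O8 until formaldehyde is added. One equivalent of base and a prompt quench are used so that no free alkoxide persists next to the methylene lactone.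

**Step 11**
Reactants: 19 (4R,5R)-5-ethenyl-4-{(1R,3R)-1-hydroxy-3,7-dimethyl-4-oxo-3-[(triethylsilyl)oxy]oct-7-en-1-yl}-3-methylideneoxolan-2-one; 20 3-methylbutanoic anhydride
Product: 21 (1R,3R)-1-[(2R,3R)-2-ethenyl-4-methylidene-5-oxooxolan-3-yl]-3,7-dimethyl-4-oxo-3-[(triethylsilyl)oxy]oct-7-en-1-yl 3-methylbutanoate
Conditions: 20, Et3N, DMAP (cat.), CH2Cl2, 0 °C to rt
Reagents that add atoms: none
Why: DMAP-catalysed acylation of the secondary C8 alcohol should give the ester with retention and drain any γ-hydroxy ketone/lactol equilibrium with the C1 ketone, the tertiary silyl ether being inert.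

**Step 12**
Reactants: 21 (1R,3R)-1-[(2R,3R)-2-ethenyl-4-methylidene-5-oxooxolan-3-yl]-3,7-dimethyl-4-oxo-3-[(triethylsilyl)oxy]oct-7-en-1-yl 3-methylbutanoate
Product: 22 (3aR,4R,6R,10Z,11aR)-6,10-dimethyl-3-methylidene-2,7-dioxo-6-[(triethylsilyl)oxy]-2,3,3a,4,5,6,7,8,9,11a-decahydrocyclodeca[b]furan-4-yl 3-methylbutanoate
Conditions: second-generation Grubbs catalyst (15 mol%), 1,4-benzoquinone (30 mol%), toluene (1 mM), 80 °C
Reagents that add atoms: none
Why: Ring-closing metathesis between the C6 vinyl group and the 1,1-disubstituted alkene, a closure with precedent for ten-membered carbocycles with a trisubstituted alkene, should release ethene and give the Z ring alkene expected for this ring size (C3 and C6 cis), the trans-lactone and quaternary C10 pre-bending the chain; no stereocentre is formed and the electron-poor methylene lactone has no productive ring-closing partner.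

**Step 13**
Reactants: 22 (3aR,4R,6R,10Z,11aR)-6,10-dimethyl-3-methylidene-2,7-dioxo-6-[(triethylsilyl)oxy]-2,3,3a,4,5,6,7,8,9,11a-decahydrocyclodeca[b]furan-4-yl 3-methylbutanoate
Product: 23 (3aR,4R,6R,10Z,11aR)-6-hydroxy-6,10-dimethyl-3-methylidene-2,7-dioxo-2,3,3a,4,5,6,7,8,9,11a-decahydrocyclodeca[b]furan-4-yl 3-methylbutanoate
Conditions: HF·pyridine, pyridine, THF, 0 °C to rt
Reagents that add atoms: none
Why: Fluoride-mediated cleavage of the tertiary silyl ether under buffered, non-basic conditions should free the C10 hydroxyl without translactonisation, ester cleavage or conjugate addition to the methylene lactone.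

**Compound list**
1 | (S)-lactic acid | C[C@H](O)C(=O)O | starting material
2 | 2,2-dimethylpropanal (pivalaldehyde) | CC(C)(C)C=O | starting material
3 | (2S,5S)-2-tert-butyl-5-methyl-1,3-dioxolan-4-one | C[C@@H]1O[C@H](C(C)(C)C)OC1=O | intermediate
4 | 3-bromoprop-1-ene (allyl bromide) | C=CCBr | starting material
5 | (2S,5R)-2-tert-butyl-5-methyl-5-(prop-2-en-1-yl)-1,3-dioxolan-4-one | C[C@]1(CC=C)O[C@H](C(C)(C)C)OC1=O | intermediate
6 | (2R)-2-hydroxy-N-methoxy-N,2-dimethylpent-4-enamide | C=CC[C@@](C)(O)C(=O)N(C)OC | intermediate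
7 | (2R)-N-methoxy-N,2-dimethyl-2-[(triethylsilyl)oxy]pent-4-enamide | C=CC[C@@](C)(O[Si](CC)(CC)CC)C(=O)N(C)OC | intermediate
8 | (2E)-but-2-enal | C/C=C/C=O | starting material
9 | (2R,4E)-N-methoxy-N,2-dimethyl-6-oxo-2-[(triethylsilyl)oxy]hex-4-enamide | O=C/C=C/C[C@@](C)(O[Si](CC)(CC)CC)C(=O)N(C)OC | intermediate
10 | vinylmagnesium bromide | C=C[Mg]Br | starting material
11 | (2R,4E)-6-hydroxy-N-methoxy-N,2-dimethyl-2-[(triethylsilyl)oxy]octa-4,7-dienamide, both C6 epimers | C=CC(O)/C=C/C[C@@](C)(O[Si](CC)(CC)CC)C(=O)N(C)OC | intermediate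
12 | 3-methylbut-3-en-1-ylmagnesium bromide | C=C(C)CC[Mg]Br | starting material
13 | (4E,7R)-3-hydroxy-7,11-dimethyl-7-[(triethylsilyl)oxy]dodeca-1,4,11-trien-8-one, both C3 epimers | C=CC(O)/C=C/C[C@@](C)(O[Si](CC)(CC)CC)C(=O)CCC(C)=C | intermediate
14 | (1R)-1-[(2R,3R)-3-{(2R)-2,6-dimethyl-3-oxo-2-[(triethylsilyl)oxy]hept-6-en-1-yl}oxiran-2-yl]prop-2-en-1-ol | C=C[C@@H](O)[C@H]1O[C@@H]1C[C@@](C)(O[Si](CC)(CC)CC)C(=O)CCC(C)=C | intermediate
15 | (diethoxyphosphoryl)acetic acid | OC(=O)CP(=O)(OCC)OCC | starting material
16 | (1R)-1-[(2S,3R)-3-{(2R)-2,6-dimethyl-3-oxo-2-[(triethylsilyl)oxy]hept-6-en-1-yl}oxiran-2-yl]prop-2-en-1-yl (diethoxyphosphoryl)acetate | C=C[C@@H](OC(=O)CP(=O)(OCC)OCC)[C@H]1O[C@@H]1C[C@@](C)(O[Si](CC)(CC)CC)C(=O)CCC(C)=C | intermediate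
17 | formaldehyde (used as paraformaldehyde) | C=O | starting material
18 | diethyl {(4R,5R)-5-ethenyl-4-[(1R,3R)-1-hydroxy-3,7-dimethyl-4-oxo-3-[(triethylsilyl)oxy]oct-7-en-1-yl]-2-oxooxolan-3-yl}phosphonate, C3 epimers, present as its potassium enolate | C=C[C@H]1OC(=O)C(P(=O)(OCC)OCC)[C@@H]1[C@H](O)C[C@@](C)(O[Si](CC)(CC)CC)C(=O)CCC(C)=C | intermediate
19 | (4R,5R)-5-ethenyl-4-{(1R,3R)-1-hydroxy-3,7-dimethyl-4-oxo-3-[(triethylsilyl)oxy]oct-7-en-1-yl}-3-methylideneoxolan-2-one | C=C[C@H]1OC(=O)C(=C)[C@@H]1[C@H](O)C[C@@](C)(O[Si](CC)(CC)CC)C(=O)CCC(C)=C | intermediate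
20 | 3-methylbutanoic anhydride | CC(C)CC(=O)OC(=O)CC(C)C | starting material
21 | (1R,3R)-1-[(2R,3R)-2-ethenyl-4-methylidene-5-oxooxolan-3-yl]-3,7-dimethyl-4-oxo-3-[(triethylsilyl)oxy]oct-7-en-1-yl 3-methylbutanoate | C=C[C@H]1OC(=O)C(=C)[C@@H]1[C@H](OC(=O)CC(C)C)C[C@@](C)(O[Si](CC)(CC)CC)C(=O)CCC(C)=C | intermediate
22 | (3aR,4R,6R,10Z,11aR)-6,10-dimethyl-3-methylidene-2,7-dioxo-6-[(triethylsilyl)oxy]-2,3,3a,4,5,6,7,8,9,11a-decahydrocyclodeca[b]furan-4-yl 3-methylbutanoate | C=C1C(=O)O[C@@H]2/C=C(/C)CCC(=O)[C@](C)(O[Si](CC)(CC)CC)C[C@@H](OC(=O)CC(C)C)[C@@H]12 | intermediate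
23 | (3aR,4R,6R,10Z,11aR)-6-hydroxy-6,10-dimethyl-3-methylidene-2,7-dioxo-2,3,3a,4,5,6,7,8,9,11a-decahydrocyclodeca[b]furan-4-yl 3-methylbutanoate | C=C1C(=O)O[C@@H]2/C=C(/C)CCC(=O)[C@](C)(O)C[C@@H](OC(=O)CC(C)C)[C@@H]12 | target

**Totals**
Total step count: 13. Longest linear sequence: 13 steps (from 1).

**Steps most likely to fail**

1. Step 10 (the proposed new method). The C-alkylation may be slow because the ester must reach its s-cis rotamer and the enolate is endocyclic. Reversible O-alkylation through the enolate oxygen, 6-endo opening at C8 or acyl transfer to the C8 alkoxide could then take over. The fallback uses known chemistry, sets out from 14 and returns at 21. Compound 14 would be O-alkylated (propargyl bromide, Ag2O, CH2Cl2) to the prop-2-yn-1-yl ether of 14 F1. Cp2TiCl (trivalent titanium, made from Cp2TiCl2 and Zn, THF, rt) would open the epoxide homolytically at C7 with the C8–O bond kept. The C7 radical would close 5-exo-dig onto the alkyne, trans to the vinyl group, and after hydrogen-atom capture give the 3-methylidenetetrahydrofuran alcohol F2. This reductive epoxide-opening radical cyclisation is established for propargyl ethers of 2,3-epoxy alcohols. Acylation with 20 (Et3N, DMAP) would give the isovalerate of that tetrahydrofuran F3. Allylic oxidation of the ring O–CH2 group of F3 with CrO3·2 pyridine in CH2Cl2 would give lactone 21.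

2. Step 12. Ring closure may lose to intermolecular metathesis (oligomers), or the catalyst may engage the 1,1-disubstituted alkene too slowly because the trans-fused lactone and the C8 ester hold the two alkenes apart. The fallback sets out from 16 and returns at 22; it reverses the order of ring construction. Compound 16, which has no fused ring, would be cyclised first (second-generation Grubbs catalyst, toluene, 1 mM, 80 °C) to the ten-membered Z-cycloalkene epoxy phosphonoacetate F4. The step-10 sequence (KOtBu, then (CH2O)n), by then proven on the open chain, would close the lactone across the ring to the 8-hydroxy lactone F5. Acylation with 20 would give 22.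

3. Step 8. Discrimination between the two C6 epimers may be incomplete, the vinyl group of the slow epimer may be epoxidised, or turnover may be slow because the ketone and silyl ether crowd the titanium centre. The fallback sets out from 9 and returns at 14; it makes the epoxide before the carbinol. Enal 9 would be epoxidised with H2O2 under iminium catalysis by (S)-α,α-bis[3,5-bis(trifluoromethyl)phenyl]prolinol trimethylsilyl ether to the trans-(2S,3R)-epoxy aldehyde F6. Addition of 10 at −78 °C (Felkin–Anh, anti) would give the erythro epoxy alcohol Weinreb amide F7. Reagent 12 (2.2 equiv, THF, −20 °C) would convert its amide into the ketone of 14.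

**Further compounds**
F1 | step 10 | prop-2-yn-1-yl ether of 14 | C=C[C@@H](OCC#C)[C@H]1O[C@@H]1C[C@@](C)(O[Si](CC)(CC)CC)C(=O)CCC(C)=C
F2 | step 10 | (1R,3R)-1-[(2R,3R)-2-ethenyl-4-methylideneoxolan-3-yl]-1-hydroxy-3,7-dimethyl-3-[(triethylsilyl)oxy]oct-7-en-4-one | C=C[C@H]1OCC(=C)[C@@H]1[C@H](O)C[C@@](C)(O[Si](CC)(CC)CC)C(=O)CCC(C)=C
F3 | step 10 | 3-methylbutanoate of F2 | C=C[C@H]1OCC(=C)[C@@H]1[C@H](OC(=O)CC(C)C)C[C@@](C)(O[Si](CC)(CC)CC)C(=O)CCC(C)=C
F4 | step 12 | ten-membered (Z)-cycloalkene epoxy phosphonoacetate (ring-closed 16) | CCOP(=O)(OCC)CC(=O)O[C@@H]1/C=C(/C)CCC(=O)[C@](C)(O[Si](CC)(CC)CC)C[C@H]2O[C@H]12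
F5 | step 12 | 8-hydroxy lactone (O-desacyl 22) | C=C1C(=O)O[C@@H]2/C=C(/C)CCC(=O)[C@](C)(O[Si](CC)(CC)CC)C[C@@H](O)[C@@H]12
F6 | step 8 | (2R)-3-[(2R,3S)-3-formyloxiran-2-yl]-N-methoxy-N,2-dimethyl-2-[(triethylsilyl)oxy]propanamide | O=C[C@H]1O[C@@H]1C[C@@](C)(O[Si](CC)(CC)CC)C(=O)N(C)OC
F7 | step 8 | Weinreb amide analogue of 14 (erythro epoxy alcohol) | C=C[C@@H](O)[C@H]1O[C@@H]1C[C@@](C)(O[Si](CC)(CC)CC)C(=O)N(C)OC
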